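**Strategy.** The quinone ring (C1 carbonyl, C2 acetoxy, C3 aryl, C4 carbonyl, C5–H, C6 aryl) is opened at the C4–C5 bond. A Moore rearrangement makes this bond: a squarate-derived 4-hydroxy-4-(1-arylvinyl)cyclobutenone opens on heating to a dienylketene whose ketene carbon (future C4) closes onto the vinyl methylene (future C5) by 6π-electrocyclisation; tautomerisation and oxidation deliver the quinone in one operation. The step exploits the lone ring hydrogen at C5 beside the C4 carbonyl and the contiguous C1–C2–C3–C4 oxygen/aryl pattern, which is the four-carbon squarate unit. The precursor is a four-membered ring carrying the C3 aryl, a tert-butoxy group as latent C2 acetate, and a carbinol bearing the arylvinyl group.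

Key step: step 5

Remark: di-tert-butyl squarate (1) is taken as a catalogue compound; the target has no stereocentre, and the single carbinol centre made on the way (in 4, 5 and 11) is racemic and is erased in steps 1 and 5.

**Step 1**
Reactants: 1 di-tert-butyl squarate (3,4-di-tert-butoxycyclobut-3-ene-1,2-dione); 2 (4-bromophenoxy)(tert-butyl)dimethylsilane
Product: 6 3-tert-butoxy-4-[4-(tert-butyldimethylsilyloxy)phenyl]cyclobut-3-ene-1,2-dione, via aryllithium 3 (not isolated), via lithium alkoxide 4 (not isolated), via trifluoroacetate 5 (not isolated)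
Conditions: 2, n-BuLi, THF, −78 °C; then 1, −78 °C; then (CF3CO)2O, −78 to 0 °C; aq. NaHCO3 work-up
Reagents that add atoms: none
Why: Bromine–lithium exchange and 1,2-addition of the aryllithium to one squarate carbonyl are followed by O-trifluoroacetylation, ionisation and loss of the tert-butyl group from the resulting oxocarbenium ion, the established carbonyl-transposition route from squarate esters to 3-alkoxy-4-arylcyclobutenediones, under which the aryl silyl ether should be inert.

**Step 2**
Reactants: 7 4'-hydroxyacetophenone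
Product: 8 4'-(tert-butyldimethylsilyloxy)acetophenone
Conditions: TBSCl, imidazole, DMF, rt
Reagents that add atoms: tert-butyldimethylsilyl chloride, CC(C)(C)[Si](C)(C)Cl
Why: Standard imidazole-promoted O-silylation of a phenol, which leaves the ketone untouched.

**Step 3**
Reactants: 8 4'-(tert-butyldimethylsilyloxy)acetophenone
Product: 9 1-(1-bromoethenyl)-4-(tert-butyldimethylsilyloxy)benzene
Conditions: (PhO)3P, Br2, CH2Cl2, −60 °C; then Et3N, 8, −60 °C to reflux
Reagents that add atoms: bromine, BrBr
Why: Deoxybromination of an enolisable methyl ketone with the preformed triphenyl phosphite–bromine adduct, in which the activated ketone oxygen leaves as triphenyl phosphate and Et3N removes HBr to give the 1-bromoalkene, with no free bromine left to attack the electron-rich ring.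

**Step 4**
Reactants: 9 1-(1-bromoethenyl)-4-(tert-butyldimethylsilyloxy)benzene; 6 3-tert-butoxy-4-[4-(tert-butyldimethylsilyloxy)phenyl]cyclobut-3-ene-1,2-dione
Product: 11 racemic 3-tert-butoxy-4-hydroxy-2-[4-(tert-butyldimethylsilyloxy)phenyl]-4-{1-[4-(tert-butyldimethylsilyloxy)phenyl]ethenyl}cyclobut-2-en-1-one, via vinyllithium 10 (not isolated)
Conditions: 9, t-BuLi (2 equiv), THF, −78 °C; then 6, THF, −78 °C; aq. NH4Cl
Reagents that add atoms: none
Why: Bromine–lithium exchange gives the 1-arylvinyllithium, which undergoes 1,2-addition at the more electrophilic, ketone-like carbonyl of 6 (the one on the tert-butoxy-bearing carbon, the other being a deactivated vinylogous ester carbonyl), the regiochemistry established for 3-alkoxy-4-substituted cyclobutenediones; the new carbinol centre forms as a racemate and is erased in step 5.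

**Step 5**
Reactants: 11 racemic 3-tert-butoxy-4-hydroxy-2-[4-(tert-butyldimethylsilyloxy)phenyl]-4-{1-[4-(tert-butyldimethylsilyloxy)phenyl]ethenyl}cyclobut-2-en-1-one
Product: 15 2-tert-butoxy-3,6-bis[4-(tert-butyldimethylsilyloxy)phenyl]-1,4-benzoquinone, via dienylketene 12 (not isolated), via cyclohexadienone 13 (not isolated), via hydroquinone 14 (not isolated)
Conditions: degassed toluene, 110 °C; cool; then Ag2O, rt
Reagents that add atoms: none
Why: Heating should trigger conrotatory 4π-electrocyclic opening of the C1–C4 bond of the cyclobutenone to dienylketene 12, which closes by thermally allowed disrotatory 6π-electrocyclisation between the ketene carbon and the terminal methylene carbon to cyclohexadienone 13; enolisation gives hydroquinone 14 and Ag2O dehydrogenates it to the quinone. The closest known reaction type is the Moore rearrangement of 4-alkenyl-4-hydroxycyclobutenones, in the substitution pattern used for hydroxyquinone synthesis from tert-butyl squarate. The six-membered quinone ring is the only ring closed, in a 6π-electrocyclic mode between two sp2 carbons of a fully conjugated six-carbon chain. No stereocentre is created, and the racemic carbinol centre of 11 becomes sp2. The step needs torquoselective outward rotation of the hydroxyl so that the arylvinyl group turns inward, cis to the ketene, instead of the hydroxyl turning inward and lactonising to a butenolide; the strong donor character of the hydroxyl secures this. The substituent pattern of the ring is already fixed by the regiochemistry of step 4, so the closure itself involves no regiochemical choice.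

**Step 6**
Reactants: 15 2-tert-butoxy-3,6-bis[4-(tert-butyldimethylsilyloxy)phenyl]-1,4-benzoquinone
Product: 17 2-acetoxy-3,6-bis[4-(tert-butyldimethylsilyloxy)phenyl]-1,4-benzoquinone, via hydroxyquinone 16 (not isolated)
Conditions: TFA, CH2Cl2, 0 °C; evaporate; then Ac2O, pyridine, CH2Cl2, 0 °C
Reagents that add atoms: acetic anhydride, CC(=O)OC(C)=O
Why: Acidolysis of the tert-butyl vinylogous ester (loss of isobutene) should unmask the acidic 2-hydroxyquinone without touching the aryl silyl ethers, and O-acylation of this vinylogous acid with Ac2O/pyridine then gives the enol acetate, reversible acyl transfer favouring the more stable 1,4-quinone tautomer.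

**Step 7**
Reactants: 17 2-acetoxy-3,6-bis[4-(tert-butyldimethylsilyloxy)phenyl]-1,4-benzoquinone
Product: 18 neonambiquinone A (2,5-bis(4-hydroxyphenyl)-3,6-dioxocyclohexa-1,4-dien-1-yl acetate)
Conditions: HF·pyridine, THF, 0 °C to rt (polypropylene vessel)
Reagents that add atoms: none
Why: Fluoride-driven desilylation of the two aryl silyl ethers (strong Si–F bond) under acidic, non-basic conditions should free both phenols while the base- and nucleophile-sensitive enol acetate of the quinone persists.

**Compound list**

1 | di-tert-butyl squarate (3,4-di-tert-butoxycyclobut-3-ene-1,2-dione) | CC(C)(C)OC1=C(OC(C)(C)C)C(=O)C1=O | starting material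
2 | (4-bromophenoxy)(tert-butyl)dimethylsilane | CC(C)(C)[Si](C)(C)Oc1ccc(Br)cc1 | starting material
3 | [4-(tert-butyldimethylsilyloxy)phenyl]lithium | [Li]c1ccc(O[Si](C)(C)C(C)(C)C)cc1 | intermediate
4 | lithium alkoxide of racemic 2,3-di-tert-butoxy-4-hydroxy-4-[4-(tert-butyldimethylsilyloxy)phenyl]cyclobut-2-en-1-one | [Li]OC1(c2ccc(O[Si](C)(C)C(C)(C)C)cc2)C(OC(C)(C)C)=C(OC(C)(C)C)C1=O | intermediate
5 | racemic 2,3-di-tert-butoxy-4-oxo-1-[4-(tert-butyldimethylsilyloxy)phenyl]cyclobut-2-en-1-yl trifluoroacetate | O=C(OC1(c2ccc(O[Si](C)(C)C(C)(C)C)cc2)C(OC(C)(C)C)=C(OC(C)(C)C)C1=O)C(F)(F)F | intermediate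
6 | 3-tert-butoxy-4-[4-(tert-butyldimethylsilyloxy)phenyl]cyclobut-3-ene-1,2-dione | CC(C)(C)OC1=C(c2ccc(O[Si](C)(C)C(C)(C)C)cc2)C(=O)C1=O | intermediate
7 | 4'-hydroxyacetophenone | CC(=O)c1ccc(O)cc1 | starting material
8 | 4'-(tert-butyldimethylsilyloxy)acetophenone | CC(=O)c1ccc(O[Si](C)(C)C(C)(C)C)cc1 | intermediate
9 | 1-(1-bromoethenyl)-4-(tert-butyldimethylsilyloxy)benzene | C=C(Br)c1ccc(O[Si](C)(C)C(C)(C)C)cc1 | intermediate
10 | {1-[4-(tert-butyldimethylsilyloxy)phenyl]ethenyl}lithium | [Li]C(=C)c1ccc(O[Si](C)(C)C(C)(C)C)cc1 | intermediate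
11 | racemic 3-tert-butoxy-4-hydroxy-2-[4-(tert-butyldimethylsilyloxy)phenyl]-4-{1-[4-(tert-butyldimethylsilyloxy)phenyl]ethenyl}cyclobut-2-en-1-one | C=C(c1ccc(O[Si](C)(C)C(C)(C)C)cc1)C1(O)C(OC(C)(C)C)=C(c2ccc(O[Si](C)(C)C(C)(C)C)cc2)C1=O | intermediate
12 | dienylketene: 3-tert-butoxy-4-hydroxy-2,5-bis[4-(tert-butyldimethylsilyloxy)phenyl]hexa-1,3,5-trien-1-one, ketenyl and arylvinyl groups cis on the central double bond | CC(C)(C)O/C(C(=C=O)c1ccc(O[Si](C)(C)C(C)(C)C)cc1)=C(\O)C(=C)c1ccc(O[Si](C)(C)C(C)(C)C)cc1 | intermediate
13 | 3-tert-butoxy-4-hydroxy-2,5-bis[4-(tert-butyldimethylsilyloxy)phenyl]cyclohexa-2,4-dien-1-one | O=C1CC(c2ccc(O[Si](C)(C)C(C)(C)C)cc2)=C(O)C(OC(C)(C)C)=C1c1ccc(O[Si](C)(C)C(C)(C)C)cc1 | intermediate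
14 | 3-tert-butoxy-2,5-bis[4-(tert-butyldimethylsilyloxy)phenyl]benzene-1,4-diol | CC(C)(C)Oc1c(O)c(-c2ccc(O[Si](C)(C)C(C)(C)C)cc2)cc(O)c1-c1ccc(O[Si](C)(C)C(C)(C)C)cc1 | intermediate
15 | 2-tert-butoxy-3,6-bis[4-(tert-butyldimethylsilyloxy)phenyl]-1,4-benzoquinone | CC(C)(C)OC1=C(c2ccc(O[Si](C)(C)C(C)(C)C)cc2)C(=O)C=C(c2ccc(O[Si](C)(C)C(C)(C)C)cc2)C1=O | intermediate
16 | 2-hydroxy-3,6-bis[4-(tert-butyldimethylsilyloxy)phenyl]-1,4-benzoquinone | OC1=C(c2ccc(O[Si](C)(C)C(C)(C)C)cc2)C(=O)C=C(c2ccc(O[Si](C)(C)C(C)(C)C)cc2)C1=O | intermediate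
17 | 2-acetoxy-3,6-bis[4-(tert-butyldimethylsilyloxy)phenyl]-1,4-benzoquinone | CC(=O)OC1=C(c2ccc(O[Si](C)(C)C(C)(C)C)cc2)C(=O)C=C(c2ccc(O[Si](C)(C)C(C)(C)C)cc2)C1=O | intermediate
18 | neonambiquinone A | CC(=O)OC1=C(c2ccc(O)cc2)C(=O)C=C(c2ccc(O)cc2)C1=O | target

**Step count and risks**

Total step count: 7. Longest linear sequence: 6 steps (steps 2, 3, 4, 5, 6, 7, from compound 7).

Steps most likely to fail:

1. Step 5. The dienylketene may be diverted before ring closure: the free hydroxyl can rotate inward and lactonise to a butenolide, the hydroxyl of a second molecule can capture the ketene, or the tert-butyl enol ether can lose isobutene on heating. The fallback sets out from compound 11 and changes the substrate instead of the heating. The carbinol is capped (TMSCl, Et3N, CH2Cl2, 0 °C) to give racemic 3-tert-butoxy-2-[4-(tert-butyldimethylsilyloxy)phenyl]-4-{1-[4-(tert-butyldimethylsilyloxy)phenyl]ethenyl}-4-(trimethylsilyloxy)cyclobut-2-en-1-one F1. The silyloxy group is a reliable outward rotor and cannot add to a ketene, so thermolysis (toluene, 110 °C) should give, by the same opening and closure, 3-tert-butoxy-2,5-bis[4-(tert-butyldimethylsilyloxy)phenyl]-4-(trimethylsilyloxy)phenol F2. Dilute aqueous citric acid should hydrolyse the labile aryl trimethylsilyl ether, and the fallback comes back to the route at compound 14, which Ag2O oxidises to 15 as before.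

2. Step 7. The acetyl group may be transferred from the quinone enol acetate (a vinylogous mixed anhydride) to the phenols as they are set free, or be solvolysed, while the silyl ethers are cleaved. The fallback sets out from compound 15 and reverses the order of the end game so that no acetate is present when silicon is removed. TFA in CH2Cl2 followed by HF·pyridine in THF should strip the tert-butyl group and both silyl groups to give 2-hydroxy-3,6-bis(4-hydroxyphenyl)-1,4-benzoquinone F3. Its quinone hydroxyl, a vinylogous carboxylic acid far more acidic than the phenols, is converted selectively into the sodium salt (one equivalent of NaHCO3), and this salt alone is acetylated (AcCl, one equivalent, THF, −40 °C). The fallback comes back to the route at compound 18.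

3. Step 4. tert-Butyllithium may dehydrobrominate bromoalkene 9 to the arylacetylene in competition with bromine–lithium exchange, so that an alkynyl instead of an alkenyl nucleophile is delivered to 6. The fallback sets out from compound 8 and replaces the bromoalkene by a Shapiro reaction. Condensation with 2,4,6-triisopropylbenzenesulfonyl hydrazide (THF, rt) gives 4'-(tert-butyldimethylsilyloxy)acetophenone 2,4,6-triisopropylbenzenesulfonylhydrazone F4. Treatment with n-BuLi (2 equiv, THF, −78 to 0 °C) should generate the same vinyllithium 10 with loss of nitrogen and sulfinate. Addition of 6 at −78 °C brings the fallback back to the route at compound 11.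

**Further compounds**

F1 | step 5 | racemic 3-tert-butoxy-2-[4-(tert-butyldimethylsilyloxy)phenyl]-4-{1-[4-(tert-butyldimethylsilyloxy)phenyl]ethenyl}-4-(trimethylsilyloxy)cyclobut-2-en-1-one | C=C(c1ccc(O[Si](C)(C)C(C)(C)C)cc1)C1(O[Si](C)(C)C)C(OC(C)(C)C)=C(c2ccc(O[Si](C)(C)C(C)(C)C)cc2)C1=O
F2 | step 5 | 3-tert-butoxy-2,5-bis[4-(tert-butyldimethylsilyloxy)phenyl]-4-(trimethylsilyloxy)phenol | CC(C)(C)Oc1c(O[Si](C)(C)C)c(-c2ccc(O[Si](C)(C)C(C)(C)C)cc2)cc(O)c1-c1ccc(O[Si](C)(C)C(C)(C)C)cc1
F3 | step 7 | 2-hydroxy-3,6-bis(4-hydroxyphenyl)-1,4-benzoquinone | OC1=C(c2ccc(O)cc2)C(=O)C=C(c2ccc(O)cc2)C1=O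
F4 | step 4 | 4'-(tert-butyldimethylsilyloxy)acetophenone (E)-2,4,6-triisopropylbenzenesulfonylhydrazone | C/C(=N\NS(=O)(=O)c1c(C(C)C)cc(C(C)C)cc1C(C)C)c1ccc(O[Si](C)(C)C(C)(C)C)cc1
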